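**Plan**

1. Enabling feature: in the bicyclo[2.2.2]octene core both bridgeheads (the C–CH3 carbon and the C–OH carbon) are bonded to the two carbons of the only ring alkene. Those two carbons also carry the ring oxygen and the acyl carbon of the dihydropyranone, so the alkene bridge is read as an acyl alkyne with a leaving group on its other carbon.
2. Retrosynthetic cuts, in order: the tetrahydrofuran C–O bond at the methyl-bearing carbon next to the cage ketone; the vinylic C–O bond of the dihydropyranone (back to C–Br and a benzylic OH); the two bridgehead–alkene C–C bonds, which opens the cage to a 5,5-dimethylcyclohexa-1,3-diene and a bromoalkynone.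
3. Forward order of rings: dimedone ring (bought), temporary 1,3-dioxane ketal, bicyclo[2.2.2]octadiene by intermolecular [4+2], dihydropyranone by addition–elimination, tetrahydrofuran by oxidative enol ether–alcohol coupling.
4. The ketal joining the CH2OH oxygen to the neighbouring enol oxygen decides which carbonyl stays free. Methylation and enolisation therefore occur only on the far side of the ring, the stereocentre is not deprotonated, and the diene conformation is locked.
5. Stereochemistry: CHPh comes from ethyl (R)-3-hydroxy-3-phenylpropanoate, whose C–O bond is never broken, and the ring CH from a lipase resolution. Both bridgeheads follow from alkyne attack on the diene face opposite the CH2O arm, and the ether carbon from the single enol ether face that the arm can reach.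

Key step: step 12

Assumption: the lipase is taken to acylate the (S)-enantiomer of 5 faster. Were the preference reversed, the (R)-acetate would be collected and cleaved with the same enzyme in phosphate buffer, which leads to the same compound 6.

**Step 1**
Reactants: 1 dimedone (5,5-dimethylcyclohexane-1,3-dione)
Product: 2 2,5,5-trimethylcyclohexane-1,3-dione
Conditions: MeI, NaOH, H2O–1,4-dioxane, reflux
Reagents that add atoms: iodomethane, CI
Why: C-alkylation of the stabilised enolate of a cyclic 1,3-diketone with iodomethane in aqueous base is the standard entry to 2-alkyl-1,3-diones, and no stereocentre is formed.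

**Step 2**
Reactants: 2 2,5,5-trimethylcyclohexane-1,3-dione
Product: 3 3-(benzyloxy)-2,5,5-trimethylcyclohex-2-en-1-one
Conditions: BnOH, TsOH (cat.), toluene, reflux, Dean–Stark trap
Reagents that add atoms: benzyl alcohol, OCc1ccccc1
Why: acid-catalysed azeotropic enol etherification of a symmetrical 1,3-dione can give only one vinylogous ester, and benzyl is chosen because it leaves later by hydrogenolysis under neutral conditions.

**Step 3**
Reactants: 3 3-(benzyloxy)-2,5,5-trimethylcyclohex-2-en-1-one
Product: 5 rac-3-(benzyloxy)-6-(hydroxymethyl)-2,5,5-trimethylcyclohex-2-en-1-one, via lithium dienolate 4 (not isolated)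
Conditions: LiN(iPr)2, THF, −78 °C; monomeric CH2O (cracked paraformaldehyde), −78 °C; AcOH
Reagents that add atoms: formaldehyde, C=O
Why: Stork–Danheiser-type kinetic α′-deprotonation of the vinylogous ester followed by aldol addition to formaldehyde places CH2OH on the carbon next to the gem-dimethyl centre, and the new stereocentre forms as a racemate.

**Step 4**
Reactants: 5 rac-3-(benzyloxy)-6-(hydroxymethyl)-2,5,5-trimethylcyclohex-2-en-1-one
Product: 6 (R)-3-(benzyloxy)-6-(hydroxymethyl)-2,5,5-trimethylcyclohex-2-en-1-one
Conditions: Burkholderia cepacia lipase, vinyl acetate, t-BuOMe, 30 °C, stopped just past half conversion; chromatography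
Reagents that add atoms: none
Why: lipase-catalysed kinetic resolution by irreversible transesterification distinguishes the enantiomers of a primary alcohol with a β-stereocentre, so the unreacted (R)-alcohol is recovered and fixes the configuration of the future ring CH.

**Step 5**
Reactants: 6 (R)-3-(benzyloxy)-6-(hydroxymethyl)-2,5,5-trimethylcyclohex-2-en-1-one
Product: 8 (4aR)-2,2,5,5,8-pentamethyl-4,4a,5,6-tetrahydro-7H-1,3-benzodioxin-7-one, via enol dione 7 (not isolated)
Conditions: H2 (1 atm), Pd/C, EtOAc, rt; filter; 2-methoxypropene, PPTS (cat.), CH2Cl2, 0 °C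
Reagents that add atoms: 2-methoxypropene, COC(C)=C
Why: hydrogenolysis frees the 1,3-dione without acid or base, and acid-catalysed ketalisation can bridge only the primary hydroxyl and the enol oxygen on the adjacent carbon (six-membered 1,3-dioxane), which moves the free carbonyl to the far side of the ring and leaves the stereocentre untouched.

**Step 6**
Reactants: 8 (4aR)-2,2,5,5,8-pentamethyl-4,4a,5,6-tetrahydro-7H-1,3-benzodioxin-7-one
Product: 10 (4aR)-2,2,5,5,6,8-hexamethyl-4,4a,5,6-tetrahydro-7H-1,3-benzodioxin-7-one (C6 epimers), via lithium dienolate 9 (not isolated)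
Conditions: LiN(iPr)2, THF, −78 °C; MeI, −78 to −20 °C
Reagents that add atoms: iodomethane, CI
Why: kinetic α′-enolate alkylation (Stork–Danheiser type) occurs at the only CH2 next to the carbonyl because the γ-hydrogen at C4a is kinetically far less acidic, and the configuration at the new methyl-bearing carbon does not matter because that carbon becomes sp2 in the next step.

**Step 7**
Reactants: 10 (4aR)-2,2,5,5,6,8-hexamethyl-4,4a,5,6-tetrahydro-7H-1,3-benzodioxin-7-one
Product: 12 (4aR)-2,2,5,5,6,8-hexamethyl-7-(triisopropylsilyloxy)-4a,5-dihydro-4H-1,3-benzodioxine (the diene), via lithium dienolate 11 (not isolated)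
Conditions: LiN(iPr)2, THF–DMPU, −78 to −40 °C; iPr3SiOTf, −78 °C; pentane extraction, Et3N-deactivated alumina
Reagents that add atoms: triisopropylsilyl trifluoromethanesulfonate, CC(C)[Si](C(C)C)(C(C)C)OS(=O)(=O)C(F)(F)F
Why: a second kinetic α′-deprotonation and O-silylation of the cross-conjugated enolate with a hard silyl triflate gives the 1-alkoxy-3-silyloxycyclohexa-1,3-diene regiospecifically, and the bulky silyl group supplies the acid stability and radical-cation lifetime needed later.

**Step 8**
Reactants: 13 ethyl (R)-3-hydroxy-3-phenylpropanoate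
Product: 14 ethyl (R)-3-phenyl-3-(triethylsilyloxy)propanoate
Conditions: Et3SiCl, imidazole, CH2Cl2, 0 °C to rt
Reagents that add atoms: chlorotriethylsilane, CC[Si](Cl)(CC)CC
Why: imidazole-promoted O-silylation masks the benzylic alcohol without touching its C–O bond, so the (R) configuration is kept, and triethylsilyl is chosen so that it leaves together with the ketal.

**Step 9**
Reactants: 14 ethyl (R)-3-phenyl-3-(triethylsilyloxy)propanoate
Product: 15 (R)-N-methoxy-N-methyl-3-phenyl-3-(triethylsilyloxy)propanamide
Conditions: MeNH(OMe)·HCl, iPrMgCl, THF, −20 to 0 °C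
Reagents that add atoms: N,O-dimethylhydroxylamine hydrochloride, CNOC.Cl
Why: aminolysis of the ester by the magnesium amide of N,O-dimethylhydroxylamine is the usual route to a Weinreb amide and is mild enough to avoid β-elimination of the silyloxy group.

**Step 10**
Reactants: 15 (R)-N-methoxy-N-methyl-3-phenyl-3-(triethylsilyloxy)propanamide; 16 ethynyltrimethylsilane
Product: 18 (R)-1-phenyl-1-(triethylsilyloxy)-5-(trimethylsilyl)pent-4-yn-3-one, via lithium (trimethylsilyl)acetylide 17 (not isolated)
Conditions: 16, nBuLi, THF, −78 °C; 15, −78 to −20 °C; AcOH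
Reagents that add atoms: none
Why: in the Weinreb ketone synthesis the chelated tetrahedral adduct of the lithium acetylide stops at mono-addition and collapses to the alkynone only on quenching.

**Step 11**
Reactants: 18 (R)-1-phenyl-1-(triethylsilyloxy)-5-(trimethylsilyl)pent-4-yn-3-one
Product: 19 (R)-5-bromo-1-phenyl-1-(triethylsilyloxy)pent-4-yn-3-one (the bromoalkynone)
Conditions: NBS, AgNO3 (cat.), acetone, rt, dark
Reagents that add atoms: N-bromosuccinimide, O=C1CCC(=O)N1Br
Why: silver-catalysed bromodesilylation of a 1-silylalkyne with N-bromosuccinimide exchanges silicon for bromine at the alkyne terminus under neutral conditions that spare the silyl ether and the ketone.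

**Step 12**
Reactants: 12 the diene; 19 the bromoalkynone
Product: 20 bicyclo[2.2.2]octadiene cycloadduct. The bridgehead oxygen and the CH2O arm are joined in the 2,2-dimethyl-1,3-dioxane, and the arm is syn to the C(CH3)=C(OSi(iPr)3) bridge. The second bridge is C(Br)=C(acyl) with Br next to the methyl bridgehead, and the side chain is (R)-CH2CH(OSiEt3)Ph.
Conditions: toluene (concentrated), BHT (cat.), 65 °C, sealed tube, dark
Reagents that add atoms: none
Why: Normal-electron-demand Diels–Alder reaction, concerted but asynchronous, of an s-cis-locked 1-alkoxy-3-silyloxycyclohexa-1,3-diene with an electron-poor haloalkynone; cycloadditions of cyclic 1,3-dioxygenated cyclohexadienes with alkynyl ketones, and of 3-bromopropiolates with dienes, are the closest known cases. The single new six-membered ring, which completes the bicyclo[2.2.2]octadiene, closes by the cycloaddition itself through the bonds C(CH3) terminus–C(Br) and C(O-ketal) terminus–C(acyl). The regioselectivity that is needed is secured by the two oxygen donors, which put the largest HOMO coefficient on the methyl-bearing terminus, and by the ketone, which puts the largest LUMO coefficient on the bromine-bearing β-carbon. The two bridgehead stereocentres are set together by the face of attack, which C4a controls: the fused ketal holds the CH2O carbon pseudo-equatorial, so the pseudo-axial methyl of the gem-dimethyl group, the axial ketal methyl and the CH2O arm all lie on one face and only the pseudo-axial C4a–H lies on the other. Addition to that open face places the CH2O arm over the new silyl enol ether bridge, as the tetrahydrofuran requires, while the remote (R)-carbinol is a spectator. A non-polar medium disfavours stepwise conjugate addition with loss of bromide, and the temperature stays well below that at which the adduct would expel its saturated bridge (Alder–Rickert retro-cycloaddition) and aromatise.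

**Step 13**
Reactants: 20 bicyclo[2.2.2]octadiene cycloadduct
Product: 22 dihydropyranone diol ((R)-2-phenyl-2,3-dihydropyran-4-one fused to the former bromoalkene bridge, with the triisopropylsilyl enol ether, bridgehead OH and CH2OH retained), via bromoenone triol 21 (not isolated)
Conditions: PPTS (cat.), MeOH, 0 °C; evaporate; K2CO3, MeCN, rt
Reagents that add atoms: none
Why: mild acid-catalysed methanolysis should remove the strained 2,2-dimethyl-1,3-dioxane and the triethylsilyl ether faster than the hindered tetrasubstituted silyl enol ether is protonated, after which the freed benzylic hydroxyl closes the dihydropyranone by 6-endo conjugate addition–elimination on the β-bromoenone with retention at the carbinol carbon, the bridgehead alcohol being safe from retro-aldol cleavage while the cage ketone stays masked.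

**Step 14**
Reactants: 22 dihydropyranone diol
Product: 23 CNP0322161.2 (target; CHPh R, ring CH R, ether carbon S, methyl bridgehead R, carbinol bridgehead R)
Conditions: constant-current electrolysis (undivided cell, reticulated vitreous carbon anode, Pt cathode), Et4NOTs, 2,6-lutidine, MeOH–THF, rt
Reagents that add atoms: none
Why: in this anodic enol ether–alcohol coupling, a known route to tetrahydrofurans with fully substituted ether carbons, one-electron oxidation reverses the polarity of the methyl-bearing enol ether carbon, the primary hydroxyl held over it in the cleft between the two bridges adds 5-exo from the only face it can reach (ether carbon S, methyl turned toward the pyranone bridge), and a second oxidation with loss of silicon to methanol gives the ketone without ever placing a leaving group next to the free bridgehead carbinol.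

**Compound list**

1 | dimedone (5,5-dimethylcyclohexane-1,3-dione) | CC1(C)CC(=O)CC(=O)C1 | starting material
2 | 2,5,5-trimethylcyclohexane-1,3-dione | CC1C(=O)CC(C)(C)CC1=O | intermediate
3 | 3-(benzyloxy)-2,5,5-trimethylcyclohex-2-en-1-one | CC1=C(OCc2ccccc2)CC(C)(C)CC1=O | intermediate
4 | lithium cross-conjugated dienolate of 3 | CC1=C(OCc2ccccc2)CC(C)(C)C=C1O[Li] | intermediate
5 | rac-3-(benzyloxy)-6-(hydroxymethyl)-2,5,5-trimethylcyclohex-2-en-1-one | CC1=C(OCc2ccccc2)CC(C)(C)C(CO)C1=O | intermediate
6 | (R)-3-(benzyloxy)-6-(hydroxymethyl)-2,5,5-trimethylcyclohex-2-en-1-one | CC1=C(OCc2ccccc2)CC(C)(C)[C@H](CO)C1=O | intermediate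
7 | (R)-3-hydroxy-4-(hydroxymethyl)-2,5,5-trimethylcyclohex-2-en-1-one (enol form of the dione) | CC1=C(O)[C@@H](CO)C(C)(C)CC1=O | intermediate
8 | (4aR)-2,2,5,5,8-pentamethyl-4,4a,5,6-tetrahydro-7H-1,3-benzodioxin-7-one | O=C1CC(C)(C)[C@@H]2COC(C)(C)OC2=C1C | intermediate
9 | lithium cross-conjugated dienolate of 8 | [Li]OC1=CC(C)(C)[C@@H]2COC(C)(C)OC2=C1C | intermediate
10 | (4aR)-2,2,5,5,6,8-hexamethyl-4,4a,5,6-tetrahydro-7H-1,3-benzodioxin-7-one (C6 epimers) | O=C1C(C)C(C)(C)[C@@H]2COC(C)(C)OC2=C1C | intermediate
11 | lithium cross-conjugated dienolate of 10 | [Li]OC1=C(C)C(C)(C)[C@@H]2COC(C)(C)OC2=C1C | intermediate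
12 | (4aR)-2,2,5,5,6,8-hexamethyl-7-(triisopropylsilyloxy)-4a,5-dihydro-4H-1,3-benzodioxine | CC(C)[Si](C(C)C)(C(C)C)OC1=C(C)C(C)(C)[C@@H]2COC(C)(C)OC2=C1C | intermediate
13 | ethyl (R)-3-hydroxy-3-phenylpropanoate | CCOC(=O)C[C@@H](O)c1ccccc1 | starting material
14 | ethyl (R)-3-phenyl-3-(triethylsilyloxy)propanoate | CCOC(=O)C[C@@H](O[Si](CC)(CC)CC)c1ccccc1 | intermediate
15 | (R)-N-methoxy-N-methyl-3-phenyl-3-(triethylsilyloxy)propanamide | CON(C)C(=O)C[C@@H](O[Si](CC)(CC)CC)c1ccccc1 | intermediate
16 | ethynyltrimethylsilane | C#C[Si](C)(C)C | starting material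
17 | lithium (trimethylsilyl)acetylide | [Li]C#C[Si](C)(C)C | intermediate
18 | (R)-1-phenyl-1-(triethylsilyloxy)-5-(trimethylsilyl)pent-4-yn-3-one | C[Si](C)(C)C#CC(=O)C[C@@H](O[Si](CC)(CC)CC)c1ccccc1 | intermediate
19 | (R)-5-bromo-1-phenyl-1-(triethylsilyloxy)pent-4-yn-3-one | BrC#CC(=O)C[C@@H](O[Si](CC)(CC)CC)c1ccccc1 | intermediate
20 | bicyclo[2.2.2]octadiene cycloadduct (ketal, silyl enol ether, bromoenone) | CC1(C)[C@@H]3COC(C)(C)O[C@]32C(C)=C(O[Si](C(C)C)(C(C)C)C(C)C)[C@@]1(C)C(Br)=C2C(=O)C[C@@H](O[Si](CC)(CC)CC)c1ccccc1 | intermediate
21 | bromoenone triol | CC1(C)[C@H](CO)[C@]2(O)C(C)=C(O[Si](C(C)C)(C(C)C)C(C)C)[C@@]1(C)C(Br)=C2C(=O)C[C@@H](O)c1ccccc1 | intermediate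
22 | dihydropyranone diol with silyl enol ether | CC1(C)[C@H](CO)[C@]2(O)C(C)=C(O[Si](C(C)C)(C(C)C)C(C)C)[C@@]1(C)C3=C2C(=O)C[C@H](c2ccccc2)O3 | intermediate
23 | CNP0322161.2 | CC1(C)[C@@H]2CO[C@]3(C)C(=O)[C@@]1(C)C1=C(C(=O)C[C@H](c4ccccc4)O1)[C@]23O | target

Total step count: 14. Longest linear sequence: 10 (steps 1–7, then 12–14).

**Steps most likely to fail**

**Step 12.** A fully substituted diene terminus next to a quaternary carbon must bond to a bromine-bearing carbon. The cycloaddition may therefore be too slow below the temperature at which the adduct sheds its saturated bridge. Stepwise conjugate addition with loss of bromide, or transfer of bromine to the diene, may take over.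

The fallback sets out from 18 and 12 and returns at 23. It uses a smaller dienophile without a leaving group and brings in the pyranone oxygen oxidatively.
- Protodesilylation of 18 (Na2B4O7, MeOH–H2O) gives the terminal alkynone F1.
- Thermal cycloaddition of F1 with 12 gives the bromine-free cycloadduct F2.
- Methanolysis of F2 with PPTS gives the enone triol F3.
- The electrolysis of step 14 closes the tetrahydrofuran and gives the cage ketone hydroxyenone F4.
- A Wacker-type oxidative 6-endo cyclisation of the β-hydroxyenone with divalent palladium (PdCl2, CuCl, O2, Na2HPO4, DME) closes the dihydropyranone to 23.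

**Step 13.** The silyl enol ether may be protonated during methanolysis. This would be accelerated if early ring closure releases HBr, and the cage ketone could not afterwards be re-enolised selectively beside the pyranone CH2.

The fallback sets out from 20 and returns at 23. It exchanges the acid-sensitive enol ether for an acid-stable function first.
- NBS (NaHCO3, THF, −78 °C) attacks the open face and gives the α-bromoketone ketal F5.
- HCl (cat.) in MeOH, then Et3N in CH2Cl2, gives the α-bromoketone pyranone diol F6.
- AgOSO2CF3 with 2,6-di-tert-butylpyridine promotes backside displacement of the tertiary bromide by the primary hydroxyl, with inversion, to give 23.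
- The process to watch in this last reaction is a 1,2-shift of the ring bond antiperiplanar to the C–Br bond, driven by the bridgehead oxygen.

**Step 14.** The radical cation may lose silicon before the hydroxyl adds, may be captured by methanol on the open face, or may fragment.

The fallback sets out from 22 and returns at 23. It forms the same C–O bond from an oxygen radical.
- A Mitsunobu reaction with N-hydroxyphthalimide (PPh3, DIAD) gives the N-alkoxyphthalimide F7.
- Bu3SnH and AIBN in refluxing benzene release the alkoxy radical, which closes 5-exo onto the silyl enol ether and, after hydrogen transfer, gives the cage silyl ether F8.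
- Bu4NF gives the cage secondary alcohol F9.
- Dess–Martin oxidation gives 23.

**Further compounds**

F1 | step 12 | terminal alkynone, (R)-1-phenyl-1-(triethylsilyloxy)pent-4-yn-3-one | C#CC(=O)C[C@@H](O[Si](CC)(CC)CC)c1ccccc1
F2 | step 12 | bromine-free cycloadduct | CC1(C)[C@@H]3COC(C)(C)O[C@]32C(C)=C(O[Si](C(C)C)(C(C)C)C(C)C)[C@@]1(C)C=C2C(=O)C[C@@H](O[Si](CC)(CC)CC)c1ccccc1
F3 | step 12 | enone triol | CC1(C)[C@H](CO)[C@]2(O)C(C)=C(O[Si](C(C)C)(C(C)C)C(C)C)[C@@]1(C)C=C2C(=O)C[C@@H](O)c1ccccc1
F4 | step 12 | cage ketone hydroxyenone | CC1(C)[C@@H]2CO[C@]3(C)C(=O)[C@@]1(C)C=C(C(=O)C[C@@H](O)c1ccccc1)[C@]23O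
F5 | step 13 | α-bromoketone ketal | CC1(C)[C@@H]3COC(C)(C)O[C@]32[C@@](C)(Br)C(=O)[C@@]1(C)C(Br)=C2C(=O)C[C@@H](O[Si](CC)(CC)CC)c1ccccc1
F6 | step 13 | α-bromoketone pyranone diol | CC1(C)[C@H](CO)[C@]2(O)[C@@](C)(Br)C(=O)[C@@]1(C)C3=C2C(=O)C[C@H](c2ccccc2)O3
F7 | step 14 | N-alkoxyphthalimide | CC1(C)[C@H](CON4C(=O)c5ccccc5C4=O)[C@]2(O)C(C)=C(O[Si](C(C)C)(C(C)C)C(C)C)[C@@]1(C)C3=C2C(=O)C[C@H](c2ccccc2)O3
F8 | step 14 | cage silyl ether (carbinol configuration inconsequential) | CC1(C)[C@@H]2CO[C@]3(C)C(O[Si](C(C)C)(C(C)C)C(C)C)[C@@]1(C)C1=C(C(=O)C[C@H](c4ccccc4)O1)[C@]23O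
F9 | step 14 | cage secondary alcohol (carbinol configuration inconsequential) | CC1(C)[C@@H]2CO[C@]3(C)C(O)[C@@]1(C)C1=C(C(=O)C[C@H](c4ccccc4)O1)[C@]23O
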